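**Strategy.** The oxolane ring (O1, C2–C5) is closed late between C4, the carbon that carries the benzyl group, and C5, the unsubstituted O–CH2 carbon. Because C5 bears only the ring oxygen and hydrogens, it can be generated as an α-alkoxymethyl radical by photoredox decarboxylation of an O-carboxymethyl ether; C4 is held as the inner carbon of an aryl alkyne. 5-exo-dig cyclisation gives a 4-benzylidene oxolane, and hydrogenation anti to the cis C2-aryl and C3-CH2O groups then completes the all-cis ring. The precursor is the glycolic acid ether of a homopropargylic alcohol, made by allylboration of a bis(dihydrobenzofuran) aldehyde built by two Evans aldol/cyclisation rounds.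

Key step: step 19

Assumption: compounds 1, 25 and 26 are taken as catalogue chemicals, as are both enantiomers of 4-benzyloxazolidin-2-one and of the phosphoric acid TRIP.

Abbreviations: TBDPS = tert-butyldiphenylsilyl; MOM = methoxymethyl; DCC = N,N'-dicyclohexylcarbodiimide; Ar* = the aryl group of aldehyde 24 (24 = Ar*–CHO); oxolane numbering O1, C2 (aryl), C3 (CH2O), C4 (benzyl), C5 (OCH2).

Step 1
Reactants: 1 (2-hydroxy-3-methoxyphenyl)acetic acid
Product: 2 (5-bromo-2-hydroxy-3-methoxyphenyl)acetic acid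
Conditions: NBS, MeCN, 0 °C to rt
Reagents that add atoms: N-bromosuccinimide, O=C1CCC(=O)N1Br
Why: Electrophilic aromatic bromination; the free phenol should direct bromine to its only open para position (C5), which becomes the handle for the later formyl group.

Step 2
Reactants: 2 (5-bromo-2-hydroxy-3-methoxyphenyl)acetic acid
Product: 4 [5-bromo-3-methoxy-2-(methoxymethoxy)phenyl]acetic acid, via methoxymethyl ester 3 (not isolated)
Conditions: MOMCl, iPr2NEt, CH2Cl2, 0 °C to rt; then LiOH, THF/H2O, rt; 1 M HCl to pH 4, 0 °C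
Reagents that add atoms: chloromethyl methyl ether, COCCl; lithium hydroxide, [Li+].[OH-]
Why: O-alkylation of phenol and acid followed by saponification of the labile acyloxymethyl ester should leave the base-stable aryl MOM ether, which is later removed by the same acid that closes the dihydrobenzofuran.

Step 3
Reactants: 4 [5-bromo-3-methoxy-2-(methoxymethoxy)phenyl]acetic acid; 5 (S)-4-benzyloxazolidin-2-one
Product: 7 (S)-N-arylacetyl oxazolidinone, via mixed pivalic anhydride 6 (not isolated)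
Conditions: PivCl, Et3N, THF, −20 °C; then LiCl, 5, rt
Reagents that add atoms: none
Why: N-acylation of the oxazolidinone through the mixed anhydride (standard preparation of an Evans imide).

Step 4
Reactants: 4 [5-bromo-3-methoxy-2-(methoxymethoxy)phenyl]acetic acid; 8 (R)-4-benzyloxazolidin-2-one
Product: 9 (R)-N-arylacetyl oxazolidinone
Conditions: DCC, DMAP (20 mol%), CH2Cl2, 0 °C to rt
Reagents that add atoms: none
Why: Carbodiimide-mediated N-acylation of the oxazolidinone with DMAP as acyl-transfer catalyst, run in one flask directly from the free acid, gives the enantiomeric imide that is needed because the two dihydrobenzofuran rings have opposite configurations.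

Step 5
Reactants: 7 (S)-N-arylacetyl oxazolidinone; 10 4-(benzyloxy)-3-methoxybenzaldehyde
Product: 12 (2S,3S) syn-aldol adduct, via boron enolate 11 (not isolated)
Conditions: Bu2BOTf, iPr2NEt, CH2Cl2, −78 to 0 °C; 10, −78 to 0 °C; pH 7 buffer, MeOH, H2O2, 0 °C
Reagents that add atoms: none
Why: Evans syn-aldol reaction; the Z-boron enolate should react through a closed chair transition state on the face away from the auxiliary benzyl group, which sets the α-aryl centre (later C3 of ring B) and the carbinol centre both as S.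

Step 6
Reactants: 12 (2S,3S) syn-aldol adduct
Product: 14 [(2S,3R)-2-[4-(benzyloxy)-3-methoxyphenyl]-5-bromo-7-methoxy-2,3-dihydro-1-benzofuran-3-yl]methanol, via syn diol 13 (not isolated)
Conditions: LiBH4, MeOH, THF, 0 °C; then HCl in MeOH (from AcCl), rt to 40 °C
Reagents that add atoms: none
Why: Reductive cleavage of the auxiliary, then acid removes the aryl MOM ether and ionises the p-alkoxybenzylic alcohol so that the phenol closes the five-membered ring (SN1 etherification); the benzylic centre should settle trans (2S) to the fixed 3R centre.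

Step 7
Reactants: 14 ring B bromo alcohol
Product: 15 TBDPS ether of 14
Conditions: TBDPSCl, imidazole, DMF, rt
Reagents that add atoms: tert-butyl(chloro)diphenylsilane, CC(C)(C)[Si](Cl)(c1ccccc1)c1ccccc1
Why: Silylation of the primary alcohol; the TBDPS ether should survive the later aldol, hydride, acid and organolithium conditions.

Step 8
Reactants: 15 TBDPS ether of 14
Product: 17 ring B 5-carbaldehyde, via aryllithium 16 (not isolated)
Conditions: n-BuLi, THF, −78 °C; DMF, −78 to 0 °C; aq. NH4Cl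
Reagents that add atoms: N,N-dimethylformamide, CN(C)C=O
Why: Bromine–lithium exchange and formylation of the aryllithium with DMF (Bouveault aldehyde synthesis) give the electrophile for the second aldol round.

Step 9
Reactants: 9 (R)-N-arylacetyl oxazolidinone; 17 ring B 5-carbaldehyde
Product: 19 (2R,3R) syn-aldol adduct, via boron enolate 18 (not isolated)
Conditions: Bu2BOTf, iPr2NEt, CH2Cl2, −78 to 0 °C; 17, −78 to 0 °C; pH 7 buffer, MeOH, H2O2, 0 °C
Reagents that add atoms: none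
Why: Evans syn-aldol reaction with the enantiomeric auxiliary, so the new α-aryl centre (later C3 of ring A) is set R under reagent control, independent of the remote centres of ring B.

Step 10
Reactants: 19 (2R,3R) syn-aldol adduct
Product: 21 ring A bromo alcohol (2R,3S), via syn diol 20 (not isolated)
Conditions: LiBH4, MeOH, THF, 0 °C; then HCl in MeOH (from AcCl), rt
Reagents that add atoms: none
Why: Auxiliary reduction and acid-mediated SN1 ring closure as in step 6; the new benzylic centre should settle trans (2R) to the 3S centre, the ring B ether can only reclose to its trans form, and any silyl ether lost to the acid is restored in step 11.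

Step 11
Reactants: 21 ring A bromo alcohol
Product: 22 bis-TBDPS ether
Conditions: TBDPSCl, imidazole, DMF, rt
Reagents that add atoms: tert-butyl(chloro)diphenylsilane, CC(C)(C)[Si](Cl)(c1ccccc1)c1ccccc1
Why: Silylation of the primary alcohol of ring A ahead of the organolithium and allylboration steps.

Step 12
Reactants: 22 bis-TBDPS ether
Product: 24 bis(dihydrobenzofuran) aldehyde Ar*–CHO, via aryllithium 23 (not isolated)
Conditions: n-BuLi, THF, −78 °C; DMF, −78 to 0 °C; aq. NH4Cl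
Reagents that add atoms: N,N-dimethylformamide, CN(C)C=O
Why: Bromine–lithium exchange and Bouveault formylation, as in step 8.

Step 13
Reactants: 25 1-(benzyloxy)-4-bromo-2-methoxybenzene; 26 (E)-pent-2-en-4-yn-1-ol
Product: 27 (E)-5-[4-(benzyloxy)-3-methoxyphenyl]pent-2-en-4-yn-1-ol
Conditions: PdCl2(PPh3)2 (3 mol%), CuI (3 mol%), iPr2NH, 70 °C
Reagents that add atoms: none
Why: Sonogashira coupling of the aryl bromide with the terminal alkyne; the E-alkene and the free alcohol should be untouched.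

Step 14
Reactants: 27 (E)-enynol
Product: 28 (E)-enynyl allylboronic acid pinacol ester
Conditions: B2pin2, [Pd(MeCN)4](BF4)2 (5 mol%), DMSO/MeOH 1:1, 40 °C
Reagents that add atoms: bis(pinacolato)diboron, CC1(C)OB(OC1(C)C)B1OC(C)(C)C(C)(C)O1
Why: Palladium-catalysed borylation of the allylic alcohol through a π-allyl complex (allylic Miyaura-type borylation) should place boron at the unsubstituted terminus and keep the E geometry.

Step 15
Reactants: 24 bis(dihydrobenzofuran) aldehyde Ar*–CHO; 28 (E)-enynyl allylboronic acid pinacol ester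
Product: 30 (1R,2S)-1-Ar*-2-{[4-(benzyloxy)-3-methoxyphenyl]ethynyl}but-3-en-1-ol, via borate ester 29 (not isolated)
Conditions: (R)-TRIP [(R)-3,3'-bis(2,4,6-triisopropylphenyl)-1,1'-binaphthyl-2,2'-diyl hydrogen phosphate] (5 mol%), 4 Å MS, toluene, −30 °C to rt; aqueous work-up
Reagents that add atoms: none
Why: Chiral phosphoric acid-catalysed allylboration through a closed chair transition state; the E-γ-alkynyl boronate should give the anti relationship of OH and alkynyl group and the (R)-acid should direct attack to the re face of the aldehyde, which sets C2 (R) and C3 of the future oxolane with the vinyl group as a masked hydroxymethyl.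

Step 16
Reactants: 30 anti homoallylic alcohol
Product: 32 (1R,2R)-1-Ar*-2-{[4-(benzyloxy)-3-methoxyphenyl]ethynyl}propane-1,3-diol, via ozonide 31 (not isolated)
Conditions: O3 (1.05 equiv as a cold CH2Cl2 solution), CH2Cl2, −78 °C; then NaBH4, MeOH, −78 to 0 °C
Reagents that add atoms: ozone, [O-][O+]=O
Why: Ozonolysis of the terminal alkene, which should react much faster than the alkyne or the arenes when ozone is dosed, with direct hydride reduction of the ozonide so that no epimerisable α-alkynyl aldehyde accumulates.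

Step 17
Reactants: 32 alkynyl 1,3-diol
Product: 33 primary TBDPS ether of 32
Conditions: TBDPSCl (1.05 equiv), imidazole, CH2Cl2, 0 °C
Reagents that add atoms: tert-butyl(chloro)diphenylsilane, CC(C)(C)[Si](Cl)(c1ccccc1)c1ccccc1
Why: Selective silylation of the primary over the hindered secondary benzylic alcohol; the bulky ether later shields one face of the ring in step 20.

Step 18
Reactants: 33 primary TBDPS ether of 32
Product: 34 O-carboxymethyl ether (alkoxyacetic acid)
Conditions: NaH (3 equiv), BrCH2CO2H, THF, 0 °C to rt; 1 M HCl to pH 4, 0 °C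
Reagents that add atoms: bromoacetic acid, OC(=O)CBr
Why: Williamson etherification of the secondary alkoxide with sodium bromoacetate installs the O–CH2–CO2H unit whose methylene becomes C5 of the oxolane.

Step 19
Reactants: 34 O-carboxymethyl ether (alkoxyacetic acid)
Product: 35 (2R,3R)-2-Ar*-4-[4-(benzyloxy)-3-methoxybenzylidene]-3-(TBDPS-oxymethyl)oxolane (E/Z mixture)
Conditions: [Ir(dF(CF3)ppy)2(dtbbpy)]PF6 (2 mol%), K2HPO4, DMF/H2O 20:1, 450 nm LEDs, rt, degassed
Reagents that add atoms: none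
Why: The excited trivalent iridium photocatalyst oxidises the carboxylate, loss of CO2 gives the α-alkoxymethyl radical O–CH2•, this adds to the proximal alkyne carbon C4 to form the C4–C5 bond and the oxolane ring, and the α-aryl vinyl radical is reduced by the divalent iridium species and protonated. The closest known reaction types are photoredox decarboxylative Giese-type hydroalkylation of alkynes with α-oxy acids and the tin hydride-mediated cyclisation of alkoxymethyl radicals. The ring closes in the 5-exo-dig mode. No stereocentre is formed, since C4 becomes sp2 and is set in step 20, and C2 and C3 are not touched. The step needs exo over 6-endo regioselectivity and cyclisation before reduction of the first radical; the three-atom tether, the aryl group that stabilises the exo vinyl radical and the absence of a hydrogen-atom donor should secure both.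

Step 20
Reactants: 35 4-benzylidene oxolane
Product: 36 tris-TBDPS ether of the target (2R,3R,4R oxolane with free phenols)
Conditions: H2 (1 atm), 10% Pd/C, EtOAc, rt
Reagents that add atoms: none
Why: Heterogeneous syn-hydrogenation; the catalyst should approach the exocyclic alkene from the face opposite the cis C2-aryl and C3-silyloxymethyl groups, so the new C4–H lands trans to them and the benzyl group cis (4R, all-cis), while the two phenolic benzyl ethers are hydrogenolysed in the same operation.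

Step 21
Reactants: 36 tris-TBDPS ether of the target
Product: 37 CNP0395728.1 (target)
Conditions: Bu4NF, AcOH, THF, rt; aq. NH4Cl
Reagents that add atoms: none
Why: Fluoride-mediated cleavage of the three primary silyl ethers (global desilylation) under buffered conditions that should leave the benzylic ethers and all stereocentres untouched.

Compound list

1 | (2-hydroxy-3-methoxyphenyl)acetic acid | OC(=O)Cc1cccc(OC)c1O | starting material
2 | (5-bromo-2-hydroxy-3-methoxyphenyl)acetic acid | OC(=O)Cc1cc(Br)cc(OC)c1O | intermediate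
3 | methoxymethyl [5-bromo-3-methoxy-2-(methoxymethoxy)phenyl]acetate | COCOC(=O)Cc1cc(Br)cc(OC)c1OCOC | intermediate
4 | [5-bromo-3-methoxy-2-(methoxymethoxy)phenyl]acetic acid | OC(=O)Cc1cc(Br)cc(OC)c1OCOC | intermediate
5 | (S)-4-benzyloxazolidin-2-one | O=C1N[C@@H](Cc2ccccc2)CO1 | starting material
6 | mixed anhydride of acid 4 and pivalic acid | CC(C)(C)C(=O)OC(=O)Cc1cc(Br)cc(OC)c1OCOC | intermediate
7 | (S)-4-benzyl-3-{[5-bromo-3-methoxy-2-(methoxymethoxy)phenyl]acetyl}oxazolidin-2-one | O=C(Cc1cc(Br)cc(OC)c1OCOC)N1[C@@H](Cc2ccccc2)COC1=O | intermediate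
8 | (R)-4-benzyloxazolidin-2-one | O=C1N[C@H](Cc2ccccc2)CO1 | starting material
9 | (R)-4-benzyl-3-{[5-bromo-3-methoxy-2-(methoxymethoxy)phenyl]acetyl}oxazolidin-2-one | O=C(Cc1cc(Br)cc(OC)c1OCOC)N1[C@H](Cc2ccccc2)COC1=O | intermediate
10 | 4-(benzyloxy)-3-methoxybenzaldehyde | O=Cc1ccc(OCc2ccccc2)c(OC)c1 | starting material
11 | Z-dibutylboron enolate of imide 7 | CCCCB(CCCC)O/C(=C\c1cc(Br)cc(OC)c1OCOC)N1[C@@H](Cc2ccccc2)COC1=O | intermediate
12 | (S)-4-benzyl-3-[(2S,3S)-3-[4-(benzyloxy)-3-methoxyphenyl]-2-[5-bromo-3-methoxy-2-(methoxymethoxy)phenyl]-3-hydroxypropanoyl]oxazolidin-2-one | O=C(N1[C@@H](Cc2ccccc2)COC1=O)[C@@H](c1cc(Br)cc(OC)c1OCOC)[C@H](O)c1ccc(OCc2ccccc2)c(OC)c1 | intermediate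
13 | (1S,2R)-1-[4-(benzyloxy)-3-methoxyphenyl]-2-[5-bromo-3-methoxy-2-(methoxymethoxy)phenyl]propane-1,3-diol | OC[C@@H](c1cc(Br)cc(OC)c1OCOC)[C@H](O)c1ccc(OCc2ccccc2)c(OC)c1 | intermediate
14 | [(2S,3R)-2-[4-(benzyloxy)-3-methoxyphenyl]-5-bromo-7-methoxy-2,3-dihydro-1-benzofuran-3-yl]methanol (trans) | Brc1cc(OC)c2c(c1)[C@H](CO)[C@@H](c1ccc(OCc3ccccc3)c(OC)c1)O2 | intermediate
15 | (2S,3R)-2-[4-(benzyloxy)-3-methoxyphenyl]-5-bromo-7-methoxy-3-(TBDPS-oxymethyl)-2,3-dihydro-1-benzofuran | Brc1cc(OC)c2c(c1)[C@H](CO[Si](c1ccccc1)(c1ccccc1)C(C)(C)C)[C@@H](c1ccc(OCc3ccccc3)c(OC)c1)O2 | intermediate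
16 | 5-lithio analogue of 15 (aryllithium) | [Li]c1cc(OC)c2c(c1)[C@H](CO[Si](c1ccccc1)(c1ccccc1)C(C)(C)C)[C@@H](c1ccc(OCc3ccccc3)c(OC)c1)O2 | intermediate
17 | (2S,3R)-2-[4-(benzyloxy)-3-methoxyphenyl]-7-methoxy-3-(TBDPS-oxymethyl)-2,3-dihydro-1-benzofuran-5-carbaldehyde | O=Cc1cc(OC)c2c(c1)[C@H](CO[Si](c1ccccc1)(c1ccccc1)C(C)(C)C)[C@@H](c1ccc(OCc3ccccc3)c(OC)c1)O2 | intermediate
18 | Z-dibutylboron enolate of imide 9 | CCCCB(CCCC)O/C(=C\c1cc(Br)cc(OC)c1OCOC)N1[C@H](Cc2ccccc2)COC1=O | intermediate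
19 | (R)-4-benzyl-3-[(2R,3R)-2-[5-bromo-3-methoxy-2-(methoxymethoxy)phenyl]-3-hydroxy-3-(benzofuran-5-yl unit of 17)propanoyl]oxazolidin-2-one | O=C(N1[C@H](Cc2ccccc2)COC1=O)[C@H](c1cc(Br)cc(OC)c1OCOC)[C@@H](O)c1cc(OC)c2c(c1)[C@H](CO[Si](c1ccccc1)(c1ccccc1)C(C)(C)C)[C@@H](c1ccc(OCc3ccccc3)c(OC)c1)O2 | intermediate
20 | (1R,2S)-2-[5-bromo-3-methoxy-2-(methoxymethoxy)phenyl]-1-(benzofuran-5-yl unit of 17)propane-1,3-diol | OC[C@H](c1cc(Br)cc(OC)c1OCOC)[C@@H](O)c1cc(OC)c2c(c1)[C@H](CO[Si](c1ccccc1)(c1ccccc1)C(C)(C)C)[C@@H](c1ccc(OCc3ccccc3)c(OC)c1)O2 | intermediate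
21 | [(2R,3S)-5-bromo-7-methoxy-2-(benzofuran-5-yl unit of 17)-2,3-dihydro-1-benzofuran-3-yl]methanol (trans ring A on trans ring B) | Brc1cc(OC)c2c(c1)[C@@H](CO)[C@H](c1cc(OC)c3c(c1)[C@H](CO[Si](c1ccccc1)(c1ccccc1)C(C)(C)C)[C@@H](c1ccc(OCc4ccccc4)c(OC)c1)O3)O2 | intermediate
22 | TBDPS ether of 21 (bis-TBDPS aryl bromide Ar*–Br) | Brc1cc(OC)c2c(c1)[C@@H](CO[Si](c1ccccc1)(c1ccccc1)C(C)(C)C)[C@H](c1cc(OC)c3c(c1)[C@H](CO[Si](c1ccccc1)(c1ccccc1)C(C)(C)C)[C@@H](c1ccc(OCc4ccccc4)c(OC)c1)O3)O2 | intermediate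
23 | aryllithium Ar*–Li from 22 | [Li]c1cc(OC)c2c(c1)[C@@H](CO[Si](c1ccccc1)(c1ccccc1)C(C)(C)C)[C@H](c1cc(OC)c3c(c1)[C@H](CO[Si](c1ccccc1)(c1ccccc1)C(C)(C)C)[C@@H](c1ccc(OCc4ccccc4)c(OC)c1)O3)O2 | intermediate
24 | aldehyde Ar*–CHO: (2R,3S)-7-methoxy-3-(TBDPS-oxymethyl)-2-[(2S,3R)-2-[4-(benzyloxy)-3-methoxyphenyl]-7-methoxy-3-(TBDPS-oxymethyl)-2,3-dihydro-1-benzofuran-5-yl]-2,3-dihydro-1-benzofuran-5-carbaldehyde | O=Cc1cc(OC)c2c(c1)[C@@H](CO[Si](c1ccccc1)(c1ccccc1)C(C)(C)C)[C@H](c1cc(OC)c3c(c1)[C@H](CO[Si](c1ccccc1)(c1ccccc1)C(C)(C)C)[C@@H](c1ccc(OCc4ccccc4)c(OC)c1)O3)O2 | intermediate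
25 | 1-(benzyloxy)-4-bromo-2-methoxybenzene | Brc1ccc(OCc2ccccc2)c(OC)c1 | starting material
26 | (E)-pent-2-en-4-yn-1-ol | OC/C=C/C#C | starting material
27 | (E)-5-[4-(benzyloxy)-3-methoxyphenyl]pent-2-en-4-yn-1-ol | OC/C=C/C#Cc1ccc(OCc2ccccc2)c(OC)c1 | intermediate
28 | (E)-2-{5-[4-(benzyloxy)-3-methoxyphenyl]pent-2-en-4-yn-1-yl}-4,4,5,5-tetramethyl-1,3,2-dioxaborolane | CC1(C)OB(C/C=C/C#Cc2ccc(OCc3ccccc3)c(OC)c2)OC1(C)C | intermediate
29 | pinacol borate ester (O–Bpin) of alcohol 30 | CC1(C)OB(O[C@@H](c3cc(OC)c4c(c3)[C@@H](CO[Si](c3ccccc3)(c3ccccc3)C(C)(C)C)[C@H](c3cc(OC)c5c(c3)[C@H](CO[Si](c3ccccc3)(c3ccccc3)C(C)(C)C)[C@@H](c3ccc(OCc6ccccc6)c(OC)c3)O5)O4)[C@@H](C=C)C#Cc2ccc(OCc7ccccc7)c(OC)c2)OC1(C)C | intermediate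
30 | (1R,2S)-1-Ar*-2-{[4-(benzyloxy)-3-methoxyphenyl]ethynyl}but-3-en-1-ol (anti) | O[C@@H](c3cc(OC)c4c(c3)[C@@H](CO[Si](c3ccccc3)(c3ccccc3)C(C)(C)C)[C@H](c3cc(OC)c5c(c3)[C@H](CO[Si](c3ccccc3)(c3ccccc3)C(C)(C)C)[C@@H](c3ccc(OCc6ccccc6)c(OC)c3)O5)O4)[C@@H](C=C)C#Cc1ccc(OCc2ccccc2)c(OC)c1 | intermediate
31 | ozonide (3-substituted 1,2,4-trioxolane) from the vinyl group of 30 | O[C@@H](c3cc(OC)c4c(c3)[C@@H](CO[Si](c3ccccc3)(c3ccccc3)C(C)(C)C)[C@H](c3cc(OC)c5c(c3)[C@H](CO[Si](c3ccccc3)(c3ccccc3)C(C)(C)C)[C@@H](c3ccc(OCc6ccccc6)c(OC)c3)O5)O4)[C@@H](C1OCOO1)C#Cc1ccc(OCc2ccccc2)c(OC)c1 | intermediate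
32 | (1R,2R)-1-Ar*-2-{[4-(benzyloxy)-3-methoxyphenyl]ethynyl}propane-1,3-diol | O[C@@H](c3cc(OC)c4c(c3)[C@@H](CO[Si](c3ccccc3)(c3ccccc3)C(C)(C)C)[C@H](c3cc(OC)c5c(c3)[C@H](CO[Si](c3ccccc3)(c3ccccc3)C(C)(C)C)[C@@H](c3ccc(OCc6ccccc6)c(OC)c3)O5)O4)[C@@H](CO)C#Cc1ccc(OCc2ccccc2)c(OC)c1 | intermediate
33 | (1R,2R)-1-Ar*-2-{[4-(benzyloxy)-3-methoxyphenyl]ethynyl}-3-(TBDPS-oxy)propan-1-ol | O[C@@H](c3cc(OC)c4c(c3)[C@@H](CO[Si](c3ccccc3)(c3ccccc3)C(C)(C)C)[C@H](c3cc(OC)c5c(c3)[C@H](CO[Si](c3ccccc3)(c3ccccc3)C(C)(C)C)[C@@H](c3ccc(OCc6ccccc6)c(OC)c3)O5)O4)[C@@H](CO[Si](c1ccccc1)(c1ccccc1)C(C)(C)C)C#Cc1ccc(OCc2ccccc2)c(OC)c1 | intermediate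
34 | {[(1R,2R)-1-Ar*-2-{[4-(benzyloxy)-3-methoxyphenyl]ethynyl}-3-(TBDPS-oxy)propyl]oxy}acetic acid | OC(=O)CO[C@@H](c3cc(OC)c4c(c3)[C@@H](CO[Si](c3ccccc3)(c3ccccc3)C(C)(C)C)[C@H](c3cc(OC)c5c(c3)[C@H](CO[Si](c3ccccc3)(c3ccccc3)C(C)(C)C)[C@@H](c3ccc(OCc6ccccc6)c(OC)c3)O5)O4)[C@@H](CO[Si](c1ccccc1)(c1ccccc1)C(C)(C)C)C#Cc1ccc(OCc2ccccc2)c(OC)c1 | intermediate
35 | (2R,3R)-2-Ar*-4-[4-(benzyloxy)-3-methoxybenzylidene]-3-(TBDPS-oxymethyl)oxolane (E/Z mixture; 2-aryl and 3-CH2O cis) | COc1cc(C=C2CO[C@@H](c3cc(OC)c4c(c3)[C@@H](CO[Si](c3ccccc3)(c3ccccc3)C(C)(C)C)[C@H](c3cc(OC)c5c(c3)[C@H](CO[Si](c3ccccc3)(c3ccccc3)C(C)(C)C)[C@@H](c3ccc(OCc6ccccc6)c(OC)c3)O5)O4)[C@H]2CO[Si](c3ccccc3)(c3ccccc3)C(C)(C)C)ccc1OCc1ccccc1 | intermediate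
36 | tris-TBDPS ether of the target: all-cis (2R,3R,4R)-oxolane with 4-(4-hydroxy-3-methoxybenzyl) group; Ar* carries 4-hydroxy in place of 4-benzyloxy | COc1cc(C[C@H]2CO[C@@H](c3cc(OC)c4c(c3)[C@@H](CO[Si](c3ccccc3)(c3ccccc3)C(C)(C)C)[C@H](c3cc(OC)c5c(c3)[C@H](CO[Si](c3ccccc3)(c3ccccc3)C(C)(C)C)[C@@H](c3ccc(O)c(OC)c3)O5)O4)[C@H]2CO[Si](c3ccccc3)(c3ccccc3)C(C)(C)C)ccc1O | intermediate
37 | CNP0395728.1: all-cis (2R,3R,4R)-oxolane carrying ring A (2R,3S) and ring B (2S,3R) dihydrobenzofurans | COc1cc(C[C@H]2CO[C@@H](c3cc(OC)c4c(c3)[C@@H](CO)[C@H](c3cc(OC)c5c(c3)[C@H](CO)[C@@H](c3ccc(O)c(OC)c3)O5)O4)[C@H]2CO)ccc1O | target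

Total step count: 21.
Longest linear sequence: 18 steps (steps 1, 2, 3, 5–12, 15–21; compound 1 to 37).

Steps most likely to fail

Step 19 (key step). The alkoxymethyl radical may be reduced or may fragment before it cyclises, and the excited photocatalyst may oxidise the electron-rich arenes instead of the carboxylate. The fallback sets out from acid 34. Esterification with N-hydroxypyridine-2-thione (DCC, DMAP cat., CH2Cl2, dark) would give the Barton ester F1. Photolysis of F1 in the presence of Bu3SnH (benzene, visible light, rt) would generate the same radical in a chain process in which the stannane quenches the vinyl radical after 5-exo-dig closure. This comes back to the route at 35.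

Step 15. Addition to the large, electron-rich aldehyde may be slow, with erosion of face selectivity at the carbonyl or of the anti relationship. The fallback sets out from enynol 27 and aldehyde 24. Appel bromination of 27 (CBr4, PPh3, CH2Cl2, 0 °C) would give the allylic bromide F2. Aldehyde 24 would then be allylated with F2 in an asymmetric Nozaki–Hiyama–Kishi reaction (CrCl2, chiral oxazoline–sulfonamide ligand, Et3N, THF). The γ-substituted allylchromium reagent adds at its γ-carbon with anti selectivity under ligand control. This comes back to the route at 30.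

Step 18. Alkylation of the hindered secondary alkoxide may stay incomplete, and the base may induce migration of the neighbouring silyl group. The fallback sets out from alcohol 33. Rh2(OAc)4-catalysed O–H insertion of ethyl diazoacetate (CH2Cl2, rt) would give the ethyl ester F3 under neutral conditions. Saponification (LiOH, THF/H2O, then 1 M HCl to pH 4) comes back to the route at 34.

Further compounds
F1 | step 19 | 2-thioxopyridin-1(2H)-yl ester of acid 34 (Barton ester) | S=c1ccccn1OC(=O)CO[C@@H](c3cc(OC)c4c(c3)[C@@H](CO[Si](c3ccccc3)(c3ccccc3)C(C)(C)C)[C@H](c3cc(OC)c5c(c3)[C@H](CO[Si](c3ccccc3)(c3ccccc3)C(C)(C)C)[C@@H](c3ccc(OCc6ccccc6)c(OC)c3)O5)O4)[C@@H](CO[Si](c1ccccc1)(c1ccccc1)C(C)(C)C)C#Cc1ccc(OCc2ccccc2)c(OC)c1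
F2 | step 15 | (E)-5-[4-(benzyloxy)-3-methoxyphenyl]-1-bromopent-2-en-4-yne | BrC/C=C/C#Cc1ccc(OCc2ccccc2)c(OC)c1
F3 | step 18 | ethyl ester of acid 34 | CCOC(=O)CO[C@@H](c3cc(OC)c4c(c3)[C@@H](CO[Si](c3ccccc3)(c3ccccc3)C(C)(C)C)[C@H](c3cc(OC)c5c(c3)[C@H](CO[Si](c3ccccc3)(c3ccccc3)C(C)(C)C)[C@@H](c3ccc(OCc6ccccc6)c(OC)c3)O5)O4)[C@@H](CO[Si](c1ccccc1)(c1ccccc1)C(C)(C)C)C#Cc1ccc(OCc2ccccc2)c(OC)c1
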